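## Retrosynthetic overview

1. Names used: lactone = ring D (O1, C2(=O), C3, C4, C5). C3 carries C7H2–ring A and C4 carries C7'H2–ring B. Ring B carries at C5' the chain C8''H(C9''H2OH)–C7''(=O)–ring C. The labile C8'' centre is kept as a 1,3-diol (C7'' carbinol) until the last two steps (benzylic oxidation, neutral hydrogenolysis).
2. Key disconnection is C3–C4 of ring D, leading back to the open-chain (Z)-cinnamyl arylpropiolate 20, which has neither ring nor stereocentre in this sector. A rhodium–BINAP/H2 reductive enyne cyclisation closes ring D, sets C4 and brings C7' to CH2; conjugate reduction and equilibration then set C3 trans.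
3. Enabling feature: C3 and C4 each bear a benzylic carbon (C7 on ring A, C7' on ring B) and are joined the other way round by C2(=O)–O1–C5. C3≡C7 and C4=C7' can therefore be aryl-conjugated π-bonds in a 1,6-relationship across an ester, and C7' has no hydrogen-bearing substituent outside the metallacycle.
4. Ester 20 is the Steglich union of acid 19 (O-benzylvanillin, Corey–Fuchs, CO2) and alcohol 16 (Sonogashira, then Lindlar, on bromide 13).
5. Bromide 13 comes from 5-bromo-o-vanillin by one-carbon homologation, Evans syn-aldol with O-benzylvanillin (sets C8''), LiBH4 and acetonide formation. Ring order: temporary dioxane ring E (step 7), lactone ring D (step 13), ring E opened (step 15).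

Key step: step 13

Assumption: the sense of induction of (R)-BINAP in step 13 is assigned only by analogy with ester-tethered 1,6-enynes; both ligand antipodes are commercial and the one that delivers (4R) is used.

## Route

Step 1
Reactants: 1 5-bromo-2-hydroxy-3-methoxybenzaldehyde
Product: 2 2-(benzyloxy)-5-bromo-3-methoxybenzaldehyde
Conditions: BnBr, K2CO3, DMF, rt
Reagents that add atoms: benzyl bromide, BrCc1ccccc1
Why: Williamson etherification (SN2) of the acidic phenoxide installs a benzyl group that can leave at the very end under neutral hydrogenolysis.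

Step 2
Reactants: 2 2-(benzyloxy)-5-bromo-3-methoxybenzaldehyde
Product: 3 2-(benzyloxy)-5-bromo-1-methoxy-3-(2-methoxyethenyl)benzene (E/Z mixture)
Conditions: MeOCH2PPh3Cl, t-BuOK, THF, 0 °C to rt
Reagents that add atoms: (methoxymethyl)triphenylphosphonium chloride, COC[P+](c1ccccc1)(c1ccccc1)c1ccccc1.[Cl-]
Why: Wittig olefination with the non-stabilised methoxymethylene ylide adds the carbon that ends as C9'', and the alkene geometry is irrelevant because the enol ether is hydrolysed next.

Step 3
Reactants: 3 2-(benzyloxy)-5-bromo-1-methoxy-3-(2-methoxyethenyl)benzene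
Product: 5 2-[2-(benzyloxy)-5-bromo-3-methoxyphenyl]acetic acid, via arylacetaldehyde 4 (not isolated)
Conditions: 2 M HCl, THF, 45 °C; extraction; then NaClO2, NaH2PO4, 2-methyl-2-butene, t-BuOH–H2O, rt
Reagents that add atoms: water, O; sodium chlorite, [Na+].[O-]Cl=O
Why: Enol ether hydrolysis followed by Pinnick oxidation is telescoped because arylacetaldehydes self-condense, and chlorite with a hypochlorite scavenger spares the electron-rich ring and the benzyl ether.

Step 4
Reactants: 5 2-[2-(benzyloxy)-5-bromo-3-methoxyphenyl]acetic acid; 6 (R)-4-benzyl-1,3-oxazolidin-2-one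
Product: 8 (R)-4-benzyl-3-{2-[2-(benzyloxy)-5-bromo-3-methoxyphenyl]acetyl}-1,3-oxazolidin-2-one, via mixed pivalic anhydride 7 (not isolated)
Conditions: PivCl, Et3N, THF, −20 °C; then LiCl, 6, −20 °C to rt
Reagents that add atoms: pivaloyl chloride, CC(C)(C)C(=O)Cl (its atoms stay in 7 only)
Why: N-acylation of the oxazolidinone through a mixed anhydride works because the lithium-activated carbamate attacks the unhindered arylacetyl carbonyl rather than the pivaloyl one.

Step 5
Reactants: 8 (R)-4-benzyl-3-(arylacetyl)oxazolidinone; 9 4-(benzyloxy)-3-methoxybenzaldehyde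
Product: 11 (R)-4-benzyl-3-{(2R,3R)-2-[2-(benzyloxy)-5-bromo-3-methoxyphenyl]-3-[4-(benzyloxy)-3-methoxyphenyl]-3-hydroxypropanoyl}-1,3-oxazolidin-2-one, via boron enolate 10 (not isolated)
Conditions: n-Bu2BOTf, Et3N, CH2Cl2, −78 to 0 °C; 9, −78 to 0 °C; pH 7 buffer, MeOH, 30 % H2O2, 0 °C
Reagents that add atoms: dibutylboryl trifluoromethanesulfonate, CCCCB(CCCC)OS(=O)(=O)C(F)(F)F (its boron and butyl groups stay in 10 only)
Why: In the Evans syn-aldol reaction the (Z)-boron enolate reacts through a Zimmerman–Traxler chair on the face away from the auxiliary benzyl group, which sets C8'' (2R in 11, the arrangement of the target) and the sacrificial carbinol C7'' (3R).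

Step 6
Reactants: 11 syn-aldol imide
Product: 12 (1R,2S)-2-[2-(benzyloxy)-5-bromo-3-methoxyphenyl]-1-[4-(benzyloxy)-3-methoxyphenyl]propane-1,3-diol
Conditions: LiBH4, MeOH (1 equiv), THF–Et2O, 0 °C
Reagents that add atoms: none
Why: Reductive cleavage of the N-acyloxazolidinone by LiBH4 attacks the activated exocyclic carbonyl, turns it into C9''H2OH, returns the auxiliary and leaves C8'' without an adjacent carbonyl, so it cannot epimerise.

Step 7
Reactants: 12 1,3-diol
Product: 13 (4R,5S)-5-[2-(benzyloxy)-5-bromo-3-methoxyphenyl]-4-[4-(benzyloxy)-3-methoxyphenyl]-2,2-dimethyl-1,3-dioxane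
Conditions: Me2C(OMe)2, PPTS (cat.), CH2Cl2, rt
Reagents that add atoms: 2,2-dimethoxypropane, COC(C)(C)OC
Why: Acid-catalysed transketalisation closes the six-membered acetonide (ring E) and masks both hydroxyl groups in one step without touching either stereocentre.

Step 8
Reactants: 13 aryl bromide acetonide; 14 prop-2-yn-1-ol
Product: 15 3-{4-(benzyloxy)-3-[(4R,5S)-4-(4-(benzyloxy)-3-methoxyphenyl)-2,2-dimethyl-1,3-dioxan-5-yl]-5-methoxyphenyl}prop-2-yn-1-ol
Conditions: PdCl2(PhCN)2 (3 mol %), P(t-Bu)3 (6 mol %), CuI (2 mol %), i-Pr2NH, 1,4-dioxane, rt to 50 °C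
Reagents that add atoms: none
Why: In this Sonogashira coupling the bulky electron-rich phosphine lets zerovalent palladium insert into the electron-rich aryl bromide under mild conditions, and the free propargylic alcohol is tolerated.

Step 9
Reactants: 15 arylpropargyl alcohol
Product: 16 (Z)-3-{4-(benzyloxy)-3-[(4R,5S)-4-(4-(benzyloxy)-3-methoxyphenyl)-2,2-dimethyl-1,3-dioxan-5-yl]-5-methoxyphenyl}prop-2-en-1-ol
Conditions: H2 (1 atm), Pd/CaCO3 poisoned with Pb(OAc)2 (Lindlar catalyst), quinoline, EtOAc, rt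
Reagents that add atoms: none
Why: Lindlar semihydrogenation delivers H2 syn on the poisoned surface to give the (Z)-alkene and leaves the aryl benzyl ethers intact.

Step 10
Reactants: 9 4-(benzyloxy)-3-methoxybenzaldehyde
Product: 17 1-(benzyloxy)-4-(2,2-dibromoethenyl)-2-methoxybenzene
Conditions: CBr4, PPh3, CH2Cl2, 0 °C
Reagents that add atoms: carbon tetrabromide, BrC(Br)(Br)Br
Why: The first stage of the Corey–Fuchs sequence is a Wittig-type dibromoolefination that is reliable for electron-rich benzaldehydes.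

Step 11
Reactants: 17 1,1-dibromoalkene
Product: 19 3-[4-(benzyloxy)-3-methoxyphenyl]prop-2-ynoic acid, via lithium acetylide 18 (not isolated)
Conditions: n-BuLi (2.1 equiv), THF, −78 °C; CO2 (g), −78 °C to rt; 1 M HCl
Reagents that add atoms: carbon dioxide, O=C=O; n-butyllithium, [Li]CCCC (its lithium stays in 18 only)
Why: The second stage of the Corey–Fuchs sequence (elimination and lithium–bromine exchange) gives the lithium acetylide, which is carboxylated in the same flask.

Step 12
Reactants: 16 (Z)-allylic alcohol; 19 arylpropiolic acid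
Product: 20 (Z)-3-{4-(benzyloxy)-3-[(4R,5S)-4-(4-(benzyloxy)-3-methoxyphenyl)-2,2-dimethyl-1,3-dioxan-5-yl]-5-methoxyphenyl}prop-2-en-1-yl 3-[4-(benzyloxy)-3-methoxyphenyl]prop-2-ynoate
Conditions: DCC, DMAP (5 mol %), CH2Cl2, −10 to 0 °C
Reagents that add atoms: none
Why: Steglich esterification joins the two halves under neutral, cold conditions that neither isomerise the (Z)-alkene nor add to the ynoate.

Step 13
Reactants: 20 (Z)-cinnamyl arylpropiolate (1,6-enyne)
Product: 21 (R,Z)-3-[4-(benzyloxy)-3-methoxybenzylidene]-4-{4-(benzyloxy)-3-[(4R,5S)-4-(4-(benzyloxy)-3-methoxyphenyl)-2,2-dimethyl-1,3-dioxan-5-yl]-5-methoxybenzyl}dihydrofuran-2(3H)-one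
Conditions: [Rh(cod)2]OTf (5 mol %), (R)-BINAP (5 mol %), H2 (1 atm), ClCH2CH2Cl, 25 °C
Reagents that add atoms: none
Why: Proposed new method: the cationic monovalent rhodium–BINAP fragment binds the ynoate C≡C and the (Z)-styrenyl C=C of 20 and couples them oxidatively to a trivalent rhodacyclopentene, which makes the C3–C4 bond; because the rhodium-bearing carbon C7' carries only H and ring B there is no exocyclic β-hydrogen, so the Alder-ene exit is shut and H2 cleaves both Rh–C bonds to give C7'H2 and the C7–H of the benzylidene. The closest known reaction types are the hydrogen-mediated rhodium–bisphosphine reductive cyclisation of 1,6-enynes bearing terminal alkenes and the rhodium–BINAP Alder-ene cycloisomerisation of (Z)-allyl alkynoates to α-alkylidene-γ-butyrolactones; what is new is a 1,2-disubstituted styrenyl alkene in the hydrogenative manifold. Ring D closes in a 5-exo-dig/5-exo-trig sense, since each π-bond keeps its outer carbon (C7, C7') outside the new five-membered ring. The only new stereocentre, C4, is fixed in the oxidative cyclisation by the quadrants of the C2-symmetric BINAP, which select one face of the (Z)-alkene, while the remote dioxane centres are spectators. The step needs C–C coupling to precede hydrogen activation, so that plain hydrogenation of alkyne or alkene does not compete, and this is secured by the chelating 1,6-spacing through C2(=O)–O1–C5, by the electron-poor ynoate and by the cis alkene geometry that this catalyst family needs for fast metallacycle formation. Syn addition across the alkyne gives the (Z)-benzylidene (ring A cis to C2=O), a temporary oxidation level removed in step 14, and benzyl ethers and acetonide are inert to the homogeneous catalyst.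

Step 14
Reactants: 21 (R,Z)-benzylidene lactone
Product: 23 (3R,4R)-3-[4-(benzyloxy)-3-methoxybenzyl]-4-{4-(benzyloxy)-3-[(4R,5S)-4-(4-(benzyloxy)-3-methoxyphenyl)-2,2-dimethyl-1,3-dioxan-5-yl]-5-methoxybenzyl}dihydrofuran-2(3H)-one, via cis-lactone 22 (not isolated)
Conditions: NiCl2·6H2O (20 mol %), NaBH4, MeOH–THF, 0 °C; extraction; then t-BuOK (20 mol %), THF–t-BuOH, rt; AcOH quench
Reagents that add atoms: none
Why: Nickel boride conjugate reduction of the cinnamate-type C=C should deliver hydrogen anti to the C4 arm (mainly the cis-lactone), and base-catalysed epimerisation through the lactone enolate then lets C4 steer C3 to the more stable trans (3R) configuration.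

Step 15
Reactants: 23 trans-lactone acetonide
Product: 24 (3R,4R)-3-[4-(benzyloxy)-3-methoxybenzyl]-4-{4-(benzyloxy)-3-[(1R,2S)-1-(4-(benzyloxy)-3-methoxyphenyl)-1,3-dihydroxypropan-2-yl]-5-methoxybenzyl}dihydrofuran-2(3H)-one
Conditions: AcOH–H2O–THF (3:1:1), 40 °C
Reagents that add atoms: none
Why: Acid-catalysed acetal hydrolysis opens ring E, and any ionisation at the p-alkoxybenzylic C7'' is harmless because water returns the diol and that centre is erased in step 16.

Step 16
Reactants: 24 lactone diol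
Product: 25 (3R,4R)-3-[4-(benzyloxy)-3-methoxybenzyl]-4-{4-(benzyloxy)-3-[(S)-1-(4-(benzyloxy)-3-methoxyphenyl)-3-hydroxy-1-oxopropan-2-yl]-5-methoxybenzyl}dihydrofuran-2(3H)-one
Conditions: DDQ (1.1 equiv), 1,4-dioxane, rt; filtration, short neutral silica plug
Reagents that add atoms: none
Why: DDQ dehydrogenation (hydride abstraction) selects the secondary alcohol that is benzylic to the electron-rich ring C over the primary alcohol, and it runs without base, so C8'' (now S, α to the ketone) should keep its configuration.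

Step 17
Reactants: 25 tri-O-benzyl ketone
Product: 26 CNP0191394.1, (3R,4R)-4-{4-hydroxy-3-[(S)-3-hydroxy-1-(4-hydroxy-3-methoxyphenyl)-1-oxopropan-2-yl]-5-methoxybenzyl}-3-(4-hydroxy-3-methoxybenzyl)dihydrofuran-2(3H)-one
Conditions: H2 (1 atm), 10 % Pd/C, EtOAc–EtOH, rt, stopped after uptake of three equivalents
Reagents that add atoms: none
Why: Hydrogenolysis of the three aryl benzyl ethers over Pd/C is neutral and faster than reduction of the electron-rich aryl ketone, so neither acid nor base meets the labile α-aryl-β-hydroxyketone centre.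

## Compound list

| No. | Name | SMILES | Role |
|---|---|---|---|
| 1 | 5-bromo-2-hydroxy-3-methoxybenzaldehyde | O=Cc1cc(Br)cc(OC)c1O | starting material |
| 2 | 2-(benzyloxy)-5-bromo-3-methoxybenzaldehyde | O=Cc1cc(Br)cc(OC)c1OCc1ccccc1 | intermediate |
| 3 | 2-(benzyloxy)-5-bromo-1-methoxy-3-(2-methoxyethenyl)benzene (E/Z mixture) | COC=Cc1cc(Br)cc(OC)c1OCc1ccccc1 | intermediate |
| 4 | 2-[2-(benzyloxy)-5-bromo-3-methoxyphenyl]acetaldehyde | O=CCc1cc(Br)cc(OC)c1OCc1ccccc1 | intermediate |
| 5 | 2-[2-(benzyloxy)-5-bromo-3-methoxyphenyl]acetic acid | OC(=O)Cc1cc(Br)cc(OC)c1OCc1ccccc1 | intermediate |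
| 6 | (R)-4-benzyl-1,3-oxazolidin-2-one | O=C1N[C@H](Cc2ccccc2)CO1 | starting material |
| 7 | 2-[2-(benzyloxy)-5-bromo-3-methoxyphenyl]acetic pivalic anhydride | CC(C)(C)C(=O)OC(=O)Cc1cc(Br)cc(OC)c1OCc1ccccc1 | intermediate |
| 8 | (R)-4-benzyl-3-{2-[2-(benzyloxy)-5-bromo-3-methoxyphenyl]acetyl}-1,3-oxazolidin-2-one | O=C(Cc1cc(Br)cc(OC)c1OCc1ccccc1)N1[C@H](Cc2ccccc2)COC1=O | intermediate |
| 9 | 4-(benzyloxy)-3-methoxybenzaldehyde (O-benzylvanillin) | O=Cc1ccc(OCc2ccccc2)c(OC)c1 | starting material |
| 10 | (Z)-dibutylboron enolate of 8 | CCCCB(CCCC)O/C(=C\c1cc(Br)cc(OC)c1OCc1ccccc1)N1[C@H](Cc2ccccc2)COC1=O | intermediate |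
| 11 | (2R,3R)-syn-aldol imide | COc1cc(Br)cc([C@@H](C(=O)N2[C@H](Cc3ccccc3)COC2=O)[C@@H](O)c2ccc(OCc3ccccc3)c(OC)c2)c1OCc1ccccc1 | intermediate |
| 12 | (1R,2S)-2-[2-(benzyloxy)-5-bromo-3-methoxyphenyl]-1-[4-(benzyloxy)-3-methoxyphenyl]propane-1,3-diol | COc1cc(Br)cc([C@@H](CO)[C@@H](O)c2ccc(OCc3ccccc3)c(OC)c2)c1OCc1ccccc1 | intermediate |
| 13 | (4R,5S)-5-[2-(benzyloxy)-5-bromo-3-methoxyphenyl]-4-[4-(benzyloxy)-3-methoxyphenyl]-2,2-dimethyl-1,3-dioxane | COc1cc(Br)cc([C@H]2COC(C)(C)O[C@H]2c2ccc(OCc3ccccc3)c(OC)c2)c1OCc1ccccc1 | intermediate |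
| 14 | prop-2-yn-1-ol | C#CCO | starting material |
| 15 | arylpropargyl alcohol (dioxane 4R,5S) | COc1cc(C#CCO)cc([C@H]2COC(C)(C)O[C@H]2c2ccc(OCc3ccccc3)c(OC)c2)c1OCc1ccccc1 | intermediate |
| 16 | (Z)-cinnamyl alcohol (dioxane 4R,5S) | COc1cc(/C=C\CO)cc([C@H]2COC(C)(C)O[C@H]2c2ccc(OCc3ccccc3)c(OC)c2)c1OCc1ccccc1 | intermediate |
| 17 | 1-(benzyloxy)-4-(2,2-dibromoethenyl)-2-methoxybenzene | BrC(Br)=Cc1ccc(OCc2ccccc2)c(OC)c1 | intermediate |
| 18 | lithium [4-(benzyloxy)-3-methoxyphenyl]acetylide | [Li]C#Cc1ccc(OCc2ccccc2)c(OC)c1 | intermediate |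
| 19 | 3-[4-(benzyloxy)-3-methoxyphenyl]prop-2-ynoic acid | OC(=O)C#Cc1ccc(OCc2ccccc2)c(OC)c1 | intermediate |
| 20 | (Z)-cinnamyl arylpropiolate (1,6-enyne) | COc1cc(/C=C\COC(=O)C#Cc2ccc(OCc3ccccc3)c(OC)c2)cc([C@H]2COC(C)(C)O[C@H]2c2ccc(OCc3ccccc3)c(OC)c2)c1OCc1ccccc1 | intermediate |
| 21 | (R,Z)-3-benzylidene-4-benzyl lactone | COc1cc(/C=C2\C(=O)OC[C@@H]2Cc2cc(OC)c(OCc3ccccc3)c([C@H]3COC(C)(C)O[C@H]3c3ccc(OCc4ccccc4)c(OC)c3)c2)ccc1OCc1ccccc1 | intermediate |
| 22 | (3S,4R)-cis-dibenzyl lactone acetonide | COc1cc(C[C@@H]2C(=O)OC[C@@H]2Cc2cc(OC)c(OCc3ccccc3)c([C@H]3COC(C)(C)O[C@H]3c3ccc(OCc4ccccc4)c(OC)c3)c2)ccc1OCc1ccccc1 | intermediate |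
| 23 | (3R,4R)-trans-dibenzyl lactone acetonide | COc1cc(C[C@H]2C(=O)OC[C@@H]2Cc2cc(OC)c(OCc3ccccc3)c([C@H]3COC(C)(C)O[C@H]3c3ccc(OCc4ccccc4)c(OC)c3)c2)ccc1OCc1ccccc1 | intermediate |
| 24 | (3R,4R)-lactone (1R,2S)-diol | COc1cc(C[C@H]2C(=O)OC[C@@H]2Cc2cc(OC)c(OCc3ccccc3)c([C@@H](CO)[C@@H](O)c3ccc(OCc4ccccc4)c(OC)c3)c2)ccc1OCc1ccccc1 | intermediate |
| 25 | tri-O-benzyl (S)-β-hydroxyketone | COc1cc(C[C@H]2C(=O)OC[C@@H]2Cc2cc(OC)c(OCc3ccccc3)c([C@@H](CO)C(=O)c3ccc(OCc4ccccc4)c(OC)c3)c2)ccc1OCc1ccccc1 | intermediate |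
| 26 | CNP0191394.1 | COc1cc(C[C@H]2C(=O)OC[C@@H]2Cc2cc(OC)c(O)c([C@@H](CO)C(=O)c3ccc(O)c(OC)c3)c2)ccc1O | target |

## Step count

- **Total step count:** 17.
- **Longest linear sequence:** 15 (steps 1–9 and 12–17).

## Steps most likely to fail

**1. Step 13 (Proposed new method).**
- What may go wrong: plain hydrogenation of the ynoate or the styrenyl alkene may outrun metallacycle formation. The many electron-rich arenes may sequester the cationic rhodium. Facial selection on an aryl-substituted (Z)-alkene may be poorer than on alkyl-substituted ones.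
- The fallback uses known chemistry, closes the same C3–C4 bond, sets out from 16 and returns at 23.
- Diimide reduction of the alkene (2-nitrobenzenesulfonylhydrazide, Et3N, CH2Cl2, rt) should give the saturated 3-arylpropan-1-ol F1.
- Acylation with glyoxylic acid chloride p-toluenesulfonylhydrazone (PhNMe2, then Et3N, CH2Cl2, 0 °C) should give the diazoacetate F2.
- Slow addition of F2 to Rh2(4R-MPPIM)4 (1 mol %; or its antipode, whichever delivers R) in refluxing CH2Cl2 should effect enantioselective carbenoid insertion into the homobenzylic C–H bond and give the (R)-4-arylmethyl lactone F3.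
- LiHMDS (THF, −78 °C), then 4-(benzyloxy)-3-methoxybenzyl bromide, should alkylate the enolate anti to the C4 arm and give 23 directly. Steps 10–12 and 14 then become unnecessary.

**2. Step 16.**
- What may go wrong: hydride abstraction at the other electron-rich benzylic positions (C7, C7'), sluggish conversion, enolisation at C8'' promoted by the acidic hydroquinone, or retro-aldol loss of formaldehyde.
- The fallback sets out from 24 and returns at 25.
- Selective silylation of the primary hydroxyl (TBSCl, imidazole, CH2Cl2, 0 °C) should give the primary silyl ether F4.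
- Dess–Martin oxidation (CH2Cl2, 0 °C) of the only free alcohol should give the β-silyloxy ketone F5.
- HF·pyridine in THF–pyridine at 0 °C should release 25.

**3. Step 17.**
- What may go wrong: over-reduction of the aryl ketone with subsequent benzylic hydrogenolysis, slow cleavage of the hindered ring B benzyl ether, or cyclodehydration of the freed ortho-phenol onto the ketone on long contact with the catalyst support.
- The fallback sets out from 25 and arrives at 26 without any new compound (F0).
- It is a non-reductive Lewis-acid debenzylation with BCl3 and pentamethylbenzene as cation scavenger in CH2Cl2 at −78 °C, quenched cold with CHCl3–MeOH. It cleaves aryl benzyl ethers within minutes and cannot reduce the ketone.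

## Further compounds

F1 | step 13 | 3-{4-(benzyloxy)-3-[(4R,5S)-4-(4-(benzyloxy)-3-methoxyphenyl)-2,2-dimethyl-1,3-dioxan-5-yl]-5-methoxyphenyl}propan-1-ol | COc1cc(CCCO)cc([C@H]2COC(C)(C)O[C@H]2c2ccc(OCc3ccccc3)c(OC)c2)c1OCc1ccccc1
F2 | step 13 | diazoacetate of F1 | COc1cc(CCCOC(=O)C=[N+]=[N-])cc([C@H]2COC(C)(C)O[C@H]2c2ccc(OCc3ccccc3)c(OC)c2)c1OCc1ccccc1
F3 | step 13 | (R)-4-{4-(benzyloxy)-3-[(4R,5S)-4-(4-(benzyloxy)-3-methoxyphenyl)-2,2-dimethyl-1,3-dioxan-5-yl]-5-methoxybenzyl}dihydrofuran-2(3H)-one | COc1cc(C[C@H]2COC(=O)C2)cc([C@H]3COC(C)(C)O[C@H]3c3ccc(OCc4ccccc4)c(OC)c3)c1OCc1ccccc1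
F4 | step 16 | primary tert-butyldimethylsilyl ether of 24 | COc1cc(C[C@H]2C(=O)OC[C@@H]2Cc2cc(OC)c(OCc3ccccc3)c([C@@H](CO[Si](C)(C)C(C)(C)C)[C@@H](O)c3ccc(OCc4ccccc4)c(OC)c3)c2)ccc1OCc1ccccc1
F5 | step 16 | tert-butyldimethylsilyl ether of 25 | COc1cc(C[C@H]2C(=O)OC[C@@H]2Cc2cc(OC)c(OCc3ccccc3)c([C@@H](CO[Si](C)(C)C(C)(C)C)C(=O)c3ccc(OCc4ccccc4)c(OC)c3)c2)ccc1OCc1ccccc1
F0 | step 17 | none | none
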